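**Plan**

- Retrosynthesis: remove three O-benzyl groups and a blocking bromine at C6, and return the C4 carbonyl to a C4–OMe ether. Then cut ring C at O1–C2 and C3–C4, which gives styrene and a salicylaldehyde dimethyl acetal. Cut the formyl carbon from the ring position ortho to the phenol, then the ArCH2–C3(pyranone) bond, then the pyranone ring at its two bonds to the malonyl unit.
- Forward: pyranone ring (steps 1–2); methylene bridge from the formyl carbon of 2-hydroxy-4,6-bis(benzyloxy)benzaldehyde (step 4); new formyl group ortho to the phenol (step 5); pyranone O-benzylation, bromination of the last aryl C–H and acetal formation (steps 6–8); ring C by [4+2] with styrene (step 9); C4–OMe to C4=O (steps 10–11); hydrogenolysis (step 12).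
- Enabling feature: in ring C the unit C3–C2(Ph) is styrene and lies between the phenolic O1 and C4. The array O1–C8a=C4a–C4 on the phloroglucinol ring A can be raised to an alkoxy ortho-quinone methide (an oxa-diene), because the oxygens at C5, C7 and C8a stabilise positive charge at C4.
- Stereochemistry: C2 (S), the only stereocentre of the target, is set by the chiral Brønsted acid in step 9. C4 of the cycloadduct is transient and is erased in step 11. No basic step follows that could open the flavanone.

Key step: step 9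

Assumption: the sense of induction of the chiral acid cannot be predicted for this new reaction, so the catalyst antipode that leads to (2S) is taken. The C4 configuration of 17 (drawn 2,4-cis) and the alkene geometries of the non-isolated intermediates 8 and 16 are drawn for definiteness and do not affect the target.

**Route**

Step 1
Reactants: 1 3-pentanone
Product: 2 (Z)-trimethyl(pent-2-en-3-yloxy)silane (Z-major E/Z mixture, used as such)
Conditions: TMSCl, Et3N, DMF, 80 °C
Reagents that add atoms: chlorotrimethylsilane, C[Si](C)(C)Cl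
Why: Thermodynamic O-silylation of a ketone enol; the symmetrical ketone can give only one regioisomer and both alkene geometries converge in step 2.

Step 2
Reactants: 2 (Z)-trimethyl(pent-2-en-3-yloxy)silane; 3 malonyl dichloride
Product: 5 6-ethyl-4-hydroxy-5-methyl-2H-pyran-2-one, via 4-methyl-3,5-dioxoheptanoyl chloride 4 (not isolated)
Conditions: Et2O, −78 °C → rt
Reagents that add atoms: none
Why: Pyranone annulation of a silyl enol ether with malonyl dichloride: C-acylation with loss of TMSCl, then O-acylation of the new enol by the second acyl chloride with loss of HCl, places ethyl on C6 and methyl on C5.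

Step 3
Reactants: 6 2,4,6-trihydroxybenzaldehyde
Product: 7 2-hydroxy-4,6-bis(benzyloxy)benzaldehyde
Conditions: BnBr (2.05 equiv), K2CO3 (2.1 equiv), DMF, 0 °C → rt
Reagents that add atoms: benzyl bromide, BrCc1ccccc1
Why: Williamson etherification in which the para hydroxyl and one ortho hydroxyl react, while the remaining ortho hydroxyl is held back by its hydrogen bond to the formyl group, as is usual for acylphloroglucinols.

Step 4
Reactants: 7 2-hydroxy-4,6-bis(benzyloxy)benzaldehyde; 5 6-ethyl-4-hydroxy-5-methyl-2H-pyran-2-one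
Product: 9 3-[2,4-bis(benzyloxy)-6-hydroxybenzyl]-6-ethyl-4-hydroxy-5-methyl-2H-pyran-2-one, via Knoevenagel arylidene pyrandione 8 (not isolated)
Conditions: Hantzsch ester (1.1 equiv), L-proline (20 mol %), EtOH, rt
Reagents that add atoms: none
Why: Three-component reductive alkylation: proline-mediated Knoevenagel condensation at the nucleophilic C3 of the hydroxypyranone, then Hantzsch ester transfer hydrogenation of the alkylidene dione, which turns the formyl carbon into the methylene bridge before a second pyranone can add.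

Step 5
Reactants: 9 3-[2,4-bis(benzyloxy)-6-hydroxybenzyl]-6-ethyl-4-hydroxy-5-methyl-2H-pyran-2-one
Product: 11 4,6-bis(benzyloxy)-3-[(6-ethyl-4-hydroxy-5-methyl-2-oxo-2H-pyran-3-yl)methyl]-2-hydroxybenzaldehyde, via ortho-hydroxymethyl phenol 10 (not isolated)
Conditions: MgCl2 (3 equiv), Et3N (6 equiv), (CH2O)n (8 equiv), THF, reflux; then 1 M HCl
Reagents that add atoms: formaldehyde (as paraformaldehyde), C=O
Why: Magnesium-mediated ortho-formylation of phenols: the magnesium phenoxide delivers formaldehyde only to the single free carbon next to the phenolic oxygen, and the hydroxymethyl phenol is oxidised by a second formaldehyde (Oppenauer-type hydride transfer), so the formyl group is placed without regiochemical ambiguity while the hydroxypyranone, blocked at C3, is carried as its salt.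

Step 6
Reactants: 11 4,6-bis(benzyloxy)-3-[(6-ethyl-4-hydroxy-5-methyl-2-oxo-2H-pyran-3-yl)methyl]-2-hydroxybenzaldehyde
Product: 12 4,6-bis(benzyloxy)-3-{[4-(benzyloxy)-6-ethyl-5-methyl-2-oxo-2H-pyran-3-yl]methyl}-2-hydroxybenzaldehyde
Conditions: BnOH (1.05 equiv), PPh3, DIAD (1.1 equiv each), THF, 0 °C → rt
Reagents that add atoms: benzyl alcohol, OCc1ccccc1
Why: Mitsunobu O-alkylation, which for 4-hydroxy-2-pyranones goes at the 4-oxygen; the pyranone OH (pKa about 5) is deprotonated by the betaine well before the chelated salicylaldehyde OH, so one equivalent of reagents should benzylate it alone and remove the internal acid that would otherwise ionise the later acetal.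

Step 7
Reactants: 12 4,6-bis(benzyloxy)-3-{[4-(benzyloxy)-6-ethyl-5-methyl-2-oxo-2H-pyran-3-yl]methyl}-2-hydroxybenzaldehyde
Product: 13 4,6-bis(benzyloxy)-3-{[4-(benzyloxy)-6-ethyl-5-methyl-2-oxo-2H-pyran-3-yl]methyl}-5-bromo-2-hydroxybenzaldehyde
Conditions: NBS (1.05 equiv), MeCN, 0 °C, dark
Reagents that add atoms: N-bromosuccinimide, O=C1CCC(=O)N1Br
Why: Electrophilic aromatic bromination at the only unsubstituted ring carbon (para to the free phenol, between two benzyloxy groups); the bromine blocks this nucleophilic position against Friedel–Crafts alkylation by the cations of steps 8–10 and is removed with the benzyl groups in step 12.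

Step 8
Reactants: 13 4,6-bis(benzyloxy)-3-{[4-(benzyloxy)-6-ethyl-5-methyl-2-oxo-2H-pyran-3-yl]methyl}-5-bromo-2-hydroxybenzaldehyde
Product: 14 4-(benzyloxy)-3-[4,6-bis(benzyloxy)-5-bromo-3-(dimethoxymethyl)-2-hydroxybenzyl]-6-ethyl-5-methyl-2H-pyran-2-one
Conditions: HC(OMe)3 (solvent), MeOH (2 equiv), PPTS (5 mol %), rt; Et3N quench, concentration, short basic alumina plug; used at once
Reagents that add atoms: trimethyl orthoformate, COC(OC)OC; methanol, CO
Why: Acid-catalysed acetalisation driven by the orthoformate as water scavenger; quenching with amine before concentration should keep the labile ortho-hydroxy acetal from ionising.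

Step 9
Reactants: 14 4-(benzyloxy)-3-[4,6-bis(benzyloxy)-5-bromo-3-(dimethoxymethyl)-2-hydroxybenzyl]-6-ethyl-5-methyl-2H-pyran-2-one; 15 styrene
Product: 17 (2S,4S)-5,7-bis(benzyloxy)-8-{[4-(benzyloxy)-6-ethyl-5-methyl-2-oxo-2H-pyran-3-yl]methyl}-6-bromo-4-methoxy-2-phenylchromane (2,4-cis), via alkoxy ortho-quinone methide 16 (not isolated)
Conditions: styrene (10 equiv), chiral BINOL-derived imidodiphosphorimidate (IDPi) Brønsted acid (5 mol %), 5 Å MS, CHCl3, −30 → 0 °C, slow addition of 14
Reagents that add atoms: none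
Why: Proposed new method: the confined chiral acid should protonate a methoxy group of 14 and expel methanol (taken up by the sieves) to give the α-methoxybenzyl cation, i.e. the O-protonated alkoxy ortho-quinone methide 16, held to the chiral anion through the phenolic O–H; the terminal carbon of styrene then attacks the cationic carbon (C3–C4) and the phenolic oxygen captures the resulting phenyl-stabilised cation (O1–C2). The closest known reaction types are chiral Brønsted acid-catalysed [4+2] cycloadditions of ortho-quinone methides with activated or tethered alkenes and Lewis acid annulations of salicylaldehyde acetals with alkenes to racemic 4-alkoxychromans; an enantioselective intermolecular case with an alkoxy quinone methide and plain styrene is not known. The pyran ring closes as a formal inverse-demand oxa-[4+2] annulation, asynchronous to stepwise, the O1–C2 closure being a six-membered cation capture that is endo with respect to the former styrene π bond. C2 is controlled by the chiral counter-anion, which shields one face of the hydrogen-bonded ion pair toward styrene, and C4 should come out cis to C2 (phenyl endo on the E-alkoxy methide) but is erased in step 11. The step needs regioselectivity, secured by styrene polarity (cation next to phenyl, hence phenyl on C2) and by the single free phenol flanked by the pyranonylmethyl carbon, and chemoselectivity for styrene over arene nucleophiles, secured by the C6 bromine that leaves ring A without an aryl C–H, by slow addition into excess styrene, and by the fact that the product ether, lacking the second oxygen on C4, ionises much less readily than the acetal.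

Step 10
Reactants: 17 (2S,4S)-5,7-bis(benzyloxy)-8-{[4-(benzyloxy)-6-ethyl-5-methyl-2-oxo-2H-pyran-3-yl]methyl}-6-bromo-4-methoxy-2-phenylchromane
Product: 18 (2S)-5,7-bis(benzyloxy)-8-{[4-(benzyloxy)-6-ethyl-5-methyl-2-oxo-2H-pyran-3-yl]methyl}-6-bromo-2-phenylchroman-4-ol (C4 epimers)
Conditions: TsOH·H2O (0.2 equiv), THF/H2O 3:1, 0.02 M, rt → 40 °C
Reagents that add atoms: water, O
Why: SN1 solvolysis: the C4 ether, ortho/para to three ring oxygens, ionises under mild acid and water in large excess captures the cation, while C2 is not involved and keeps its configuration, and the C4 configuration is of no consequence.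

Step 11
Reactants: 18 (2S)-5,7-bis(benzyloxy)-8-{[4-(benzyloxy)-6-ethyl-5-methyl-2-oxo-2H-pyran-3-yl]methyl}-6-bromo-2-phenylchroman-4-ol
Product: 19 (2S)-5,7-bis(benzyloxy)-8-{[4-(benzyloxy)-6-ethyl-5-methyl-2-oxo-2H-pyran-3-yl]methyl}-6-bromo-2-phenylchroman-4-one
Conditions: Dess–Martin periodinane (1.3 equiv), CH2Cl2, 0 °C → rt
Reagents that add atoms: none
Why: Dess–Martin oxidation of the secondary benzylic alcohol under non-basic conditions, which avoids the base-induced retro-oxa-Michael opening that would racemise C2; both C4 epimers converge on one ketone.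

Step 12
Reactants: 19 (2S)-5,7-bis(benzyloxy)-8-{[4-(benzyloxy)-6-ethyl-5-methyl-2-oxo-2H-pyran-3-yl]methyl}-6-bromo-2-phenylchroman-4-one
Product: 20 (2S)-8-[(6-ethyl-4-hydroxy-5-methyl-2-oxo-2H-pyran-3-yl)methyl]-5,7-dihydroxy-2-phenylchroman-4-one (CNP0326321.1)
Conditions: H2 (1 atm), 10% Pd/C, NaOAc (1.2 equiv), EtOAc/MeOH, rt
Reagents that add atoms: none
Why: Heterogeneous hydrogenolysis should remove the three O-benzyl groups and the aryl bromide in one operation, the acetate buffer taking up HBr without reaching the basicity needed to open the flavanone, so C2 stays (S).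

**Compound list**

1 | 3-pentanone | CCC(=O)CC | starting material
2 | (Z)-trimethyl(pent-2-en-3-yloxy)silane | C/C=C(\O[Si](C)(C)C)CC | intermediate
3 | malonyl dichloride | O=C(Cl)CC(Cl)=O | starting material
4 | 4-methyl-3,5-dioxoheptanoyl chloride (racemic) | CCC(=O)C(C)C(=O)CC(Cl)=O | intermediate (not isolated)
5 | 6-ethyl-4-hydroxy-5-methyl-2H-pyran-2-one | CCc1oc(=O)cc(O)c1C | intermediate
6 | 2,4,6-trihydroxybenzaldehyde | O=Cc1c(O)cc(O)cc1O | starting material
7 | 2-hydroxy-4,6-bis(benzyloxy)benzaldehyde | O=Cc1c(O)cc(OCc2ccccc2)cc1OCc1ccccc1 | intermediate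
8 | (3E)-3-[2,4-bis(benzyloxy)-6-hydroxybenzylidene]-6-ethyl-5-methyl-2H-pyran-2,4(3H)-dione | CCC1=C(C)C(=O)/C(=C\c2c(O)cc(OCc3ccccc3)cc2OCc2ccccc2)C(=O)O1 | intermediate (not isolated)
9 | 3-[2,4-bis(benzyloxy)-6-hydroxybenzyl]-6-ethyl-4-hydroxy-5-methyl-2H-pyran-2-one | CCc1oc(=O)c(Cc2c(O)cc(OCc3ccccc3)cc2OCc2ccccc2)c(O)c1C | intermediate
10 | 3-[4,6-bis(benzyloxy)-2-hydroxy-3-(hydroxymethyl)benzyl]-6-ethyl-4-hydroxy-5-methyl-2H-pyran-2-one | CCc1oc(=O)c(Cc2c(O)c(CO)c(OCc3ccccc3)cc2OCc2ccccc2)c(O)c1C | intermediate (not isolated)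
11 | 4,6-bis(benzyloxy)-3-[(6-ethyl-4-hydroxy-5-methyl-2-oxo-2H-pyran-3-yl)methyl]-2-hydroxybenzaldehyde | CCc1oc(=O)c(Cc2c(O)c(C=O)c(OCc3ccccc3)cc2OCc2ccccc2)c(O)c1C | intermediate
12 | 4,6-bis(benzyloxy)-3-{[4-(benzyloxy)-6-ethyl-5-methyl-2-oxo-2H-pyran-3-yl]methyl}-2-hydroxybenzaldehyde | CCc1oc(=O)c(Cc2c(O)c(C=O)c(OCc3ccccc3)cc2OCc2ccccc2)c(OCc2ccccc2)c1C | intermediate
13 | 4,6-bis(benzyloxy)-3-{[4-(benzyloxy)-6-ethyl-5-methyl-2-oxo-2H-pyran-3-yl]methyl}-5-bromo-2-hydroxybenzaldehyde | CCc1oc(=O)c(Cc2c(O)c(C=O)c(OCc3ccccc3)c(Br)c2OCc2ccccc2)c(OCc2ccccc2)c1C | intermediate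
14 | 4-(benzyloxy)-3-[4,6-bis(benzyloxy)-5-bromo-3-(dimethoxymethyl)-2-hydroxybenzyl]-6-ethyl-5-methyl-2H-pyran-2-one | CCc1oc(=O)c(Cc2c(O)c(C(OC)OC)c(OCc3ccccc3)c(Br)c2OCc2ccccc2)c(OCc2ccccc2)c1C | intermediate (key-step precursor)
15 | styrene | C=Cc1ccccc1 | starting material
16 | 3,5-bis(benzyloxy)-2-{[4-(benzyloxy)-6-ethyl-5-methyl-2-oxo-2H-pyran-3-yl]methyl}-4-bromo-6-[(E)-methoxymethylidene]cyclohexa-2,4-dien-1-one (neutral form of the oxocarbenium ion) | CCc1oc(=O)c(CC2=C(OCc3ccccc3)C(Br)=C(OCc3ccccc3)/C(=C\OC)C2=O)c(OCc2ccccc2)c1C | intermediate (not isolated)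
17 | (2S,4S)-5,7-bis(benzyloxy)-8-{[4-(benzyloxy)-6-ethyl-5-methyl-2-oxo-2H-pyran-3-yl]methyl}-6-bromo-4-methoxy-2-phenylchromane | CCc1oc(=O)c(Cc2c(OCc3ccccc3)c(Br)c(OCc3ccccc3)c3c2O[C@H](c2ccccc2)C[C@@H]3OC)c(OCc2ccccc2)c1C | intermediate (key-step product)
18 | (2S)-5,7-bis(benzyloxy)-8-{[4-(benzyloxy)-6-ethyl-5-methyl-2-oxo-2H-pyran-3-yl]methyl}-6-bromo-2-phenylchroman-4-ol (C4 epimers, C4 left undefined) | CCc1oc(=O)c(Cc2c(OCc3ccccc3)c(Br)c(OCc3ccccc3)c3c2O[C@H](c2ccccc2)CC3O)c(OCc2ccccc2)c1C | intermediate
19 | (2S)-5,7-bis(benzyloxy)-8-{[4-(benzyloxy)-6-ethyl-5-methyl-2-oxo-2H-pyran-3-yl]methyl}-6-bromo-2-phenylchroman-4-one | CCc1oc(=O)c(Cc2c(OCc3ccccc3)c(Br)c(OCc3ccccc3)c3c2O[C@H](c2ccccc2)CC3=O)c(OCc2ccccc2)c1C | intermediate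
20 | (2S)-8-[(6-ethyl-4-hydroxy-5-methyl-2-oxo-2H-pyran-3-yl)methyl]-5,7-dihydroxy-2-phenylchroman-4-one | CCc1oc(=O)c(Cc2c(O)cc(O)c3c2O[C@H](c2ccccc2)CC3=O)c(O)c1C | target

**Count and risks**

Total steps: 12. Longest linear sequence: 11 steps (steps 1, 2, 4–12, from 3-pentanone); the branch from 2,4,6-trihydroxybenzaldehyde is 10 steps (steps 3–12).

Steps most likely to fail:

1. Step 9. The chiral anion is tied to the cation by a single hydrogen bond and styrene carries no directing group, so facial discrimination may be poor. The strongly stabilised cation may also add styrene so slowly that acid-driven oligomerisation of styrene takes over. The fallback gives up asymmetric induction in the annulation and takes the stereocentre from a kinetic resolution, using known chemistry throughout. It sets out from 14: a catalytic achiral Lewis acid (Sc(OTf)3, CH2Cl2, rt), as known for salicylaldehyde acetals and alkenes, should give the racemic cis-4-methoxyflavan F1 with styrene. Hydrolysis and Dess–Martin oxidation as in steps 10 and 11 should lead through the racemic flavan-4-ol F2 to the racemic flavanone F3. Noyori-type asymmetric transfer hydrogenation (Ru/TsDPEN, HCO2H/Et3N, EtOAc, to about half conversion), a known kinetic resolution of flavanones, is then run with the catalyst antipode that reduces the (2R)-ketone to the cis-(2R,4R)-flavan-4-ol F4. The (2S)-ketone is left untouched, and the route is rejoined at 19.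

2. Step 10. The C4 cation may lose the C3 proton to a flav-3-ene instead of being captured by water, or the exchange may stall. The fallback removes the methyl ether oxidatively and sets out from 17: DDQ in CH2Cl2/pH 7 buffer should abstract the C4 hydride, as known for benzylic methyl ethers of electron-rich arenes and for C4 of 5,7-dialkoxyflavans. Water adds to the methoxy-oxocarbenium ion and the hemiketal collapses to the ketone with loss of methanol. This makes no new compound (F0) and comes back to the route at 19, skipping step 11.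

3. Step 5. The free hydroxypyranone may sequester magnesium and consume formaldehyde in reversible aldol chemistry, so that the phenol is formylated incompletely. The fallback changes the order of events so that the phenol is the only acidic site during formylation. It sets out from 9: Mitsunobu benzylation (BnOH, PPh3, DIAD), selective for the far more acidic pyranone OH over the phenol, should give 4-(benzyloxy)-3-[2,4-bis(benzyloxy)-6-hydroxybenzyl]-6-ethyl-5-methyl-2H-pyran-2-one F5. The same magnesium-mediated ortho-formylation on F5 then comes back to the route at 12, and step 6 is no longer needed.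

**Further compounds**

F1 | step 9 | racemic cis-(2R*,4R*)-5,7-bis(benzyloxy)-8-{[4-(benzyloxy)-6-ethyl-5-methyl-2-oxo-2H-pyran-3-yl]methyl}-6-bromo-4-methoxy-2-phenylchromane (both enantiomers) | CCc1oc(=O)c(Cc2c(OCc3ccccc3)c(Br)c(OCc3ccccc3)c3c2O[C@H](c2ccccc2)C[C@@H]3OC)c(OCc2ccccc2)c1C.CCc1oc(=O)c(Cc2c(OCc3ccccc3)c(Br)c(OCc3ccccc3)c3c2O[C@@H](c2ccccc2)C[C@H]3OC)c(OCc2ccccc2)c1C
F2 | step 9 | racemic 5,7-bis(benzyloxy)-8-{[4-(benzyloxy)-6-ethyl-5-methyl-2-oxo-2H-pyran-3-yl]methyl}-6-bromo-2-phenylchroman-4-ol (stereoisomer mixture, drawn without configuration) | CCc1oc(=O)c(Cc2c(OCc3ccccc3)c(Br)c(OCc3ccccc3)c3c2OC(c2ccccc2)CC3O)c(OCc2ccccc2)c1C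
F3 | step 9 | racemic 5,7-bis(benzyloxy)-8-{[4-(benzyloxy)-6-ethyl-5-methyl-2-oxo-2H-pyran-3-yl]methyl}-6-bromo-2-phenylchroman-4-one (both enantiomers) | CCc1oc(=O)c(Cc2c(OCc3ccccc3)c(Br)c(OCc3ccccc3)c3c2O[C@H](c2ccccc2)CC3=O)c(OCc2ccccc2)c1C.CCc1oc(=O)c(Cc2c(OCc3ccccc3)c(Br)c(OCc3ccccc3)c3c2O[C@@H](c2ccccc2)CC3=O)c(OCc2ccccc2)c1C
F4 | step 9 | (2R,4R)-5,7-bis(benzyloxy)-8-{[4-(benzyloxy)-6-ethyl-5-methyl-2-oxo-2H-pyran-3-yl]methyl}-6-bromo-2-phenylchroman-4-ol (2,4-cis) | CCc1oc(=O)c(Cc2c(OCc3ccccc3)c(Br)c(OCc3ccccc3)c3c2O[C@@H](c2ccccc2)C[C@H]3O)c(OCc2ccccc2)c1C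
F0 | step 10 | none | none
F5 | step 5 | 4-(benzyloxy)-3-[2,4-bis(benzyloxy)-6-hydroxybenzyl]-6-ethyl-5-methyl-2H-pyran-2-one | CCc1oc(=O)c(Cc2c(O)cc(OCc3ccccc3)cc2OCc2ccccc2)c(OCc2ccccc2)c1C
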